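**Plan**
1. Retrosynthesis: first the eight O–CH3 bonds; then C3'–C4' and O1'–C2' of the tetraoxygenated lactone ring C' (formal [4+2] of an o-quinone methide with the enolate of a C3-bound acetaldehyde); then the C3–allyl bond; then O1–C8a and C2–C3 of lactone ring C, which excises CO2; finally C3–B, C4=CH2 and the aryl–acyl bond.
2. Forward: Friedel–Crafts acylation and methylenation give a 1,1-diarylethene; asymmetric hydroboration; copper-catalysed carboxylative lactonisation with CO2 closes ring C; anti allylation and oxidative cleavage give an aldehyde; a carbene-catalysed [4+2] with an o-quinone methide closes ring C'; BBr3 frees the phenols.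
3. Enabling feature: in ring C the O1–C2(=O) fragment is one CO2 molecule. Its two neighbours are C3 (a primary sp3 carbon that can carry boron, then copper) and C8a (a carbon of the 1,3,5-trioxygenated ring A that can carry bromine, placed there by electrophilic substitution of 1-bromo-3,5-dimethoxybenzene). They are 1,4-related through C4–C4a, so CO2 can be stitched between them to close the six-membered ring.
4. Stereochemistry: C4 from catalytic asymmetric hydroboration; C3 by substrate control (alkylation anti to the C4 aryl group); C3' and C4' from the chiral carbene catalyst (enolate face) and the endo mode (cis); no base is used after step 9.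

Key step: step 4

Assumption: locants follow chroman-2-one numbering (O1, C2, C3, C4, C4a, C5–C8, C8a), unprimed for the 5,7-dihydroxy half (rings A and C) and primed for the 5',6',7',8'-tetrahydroxy half (rings A' and C'); 1,2,3,4-tetramethoxybenzene and 4-methylbenzenesulfinic acid are treated as purchasable.

**Route**

Step 1
Reactants: 1 1-bromo-3,5-dimethoxybenzene; 2 4-methoxybenzoyl chloride
Product: 3 (2-bromo-4,6-dimethoxyphenyl)(4-methoxyphenyl)methanone
Conditions: SnCl4 (1.2 equiv), CH2Cl2, 0 °C to rt
Reagents that add atoms: none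
Why: Friedel–Crafts acylation should take place at C2 of 1, the position para to one methoxy group and ortho to the other that is less hindered than the site between the two methoxy groups, and the mild Lewis acid SnCl4 is chosen so that the methoxy group ortho to the new ketone is not cleaved.

Step 2
Reactants: 3 (2-bromo-4,6-dimethoxyphenyl)(4-methoxyphenyl)methanone
Product: 5 1-bromo-3,5-dimethoxy-2-[1-(4-methoxyphenyl)ethenyl]benzene, via tertiary alcohol 4 (not isolated)
Conditions: methylmagnesium bromide (1.5 equiv), THF, 0 to 50 °C; then TsOH·H2O (5 mol %), toluene, 60 °C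
Reagents that add atoms: methylmagnesium bromide, C[Mg]Br
Why: Grignard addition to the diaryl ketone followed by acid-catalysed E1 dehydration of the doubly benzylic tertiary alcohol 4, which can lose a proton only from its methyl group, should give the 1,1-diarylethene as the single alkene.

Step 3
Reactants: 5 1-bromo-3,5-dimethoxy-2-[1-(4-methoxyphenyl)ethenyl]benzene
Product: 6 2-[(2R)-2-(2-bromo-4,6-dimethoxyphenyl)-2-(4-methoxyphenyl)ethyl]-4,4,5,5-tetramethyl-1,3,2-dioxaborolane
Conditions: (L*)CoCl2 (L* = chiral iminopyridine–oxazoline ligand, 2 mol %), NaBHEt3 (4 mol %), pinacolborane (1.2 equiv), THF, rt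
Reagents that add atoms: pinacolborane (4,4,5,5-tetramethyl-1,3,2-dioxaborolane), B1OC(C)(C)C(C)(C)O1
Why: Cobalt-hydride-catalysed anti-Markovnikov asymmetric hydroboration of a 1,1-disubstituted aryl alkene places cobalt and then boron on the CH2 carbon (the future C3) and hydrogen on C4, and the chiral ligand, which has to tell the twisted 2,6-disubstituted bromodimethoxyphenyl ring from the flat 4-methoxyphenyl ring, is used in the enantiomeric form that delivers hydrogen to the Si face of C4 and so sets the 4R centre (R in 6).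

Step 4
Reactants: 6 2-[(2R)-2-(2-bromo-4,6-dimethoxyphenyl)-2-(4-methoxyphenyl)ethyl]-4,4,5,5-tetramethyl-1,3,2-dioxaborolane
Product: 8 (4R)-5,7-dimethoxy-4-(4-methoxyphenyl)-3,4-dihydro-2H-chromen-2-one, via potassium carboxylate 7 (not isolated)
Conditions: CuOAc (10 mol %), 1,10-phenanthroline (12 mol %), potassium tert-butoxide (1.1 equiv), toluene–DMF, rt; then CO2 (1 atm), 60 °C; then 110 °C
Reagents that add atoms: carbon dioxide, O=C=O
Why: Proposed new method: tert-butoxide adds to boron of 6 and the borate hands its primary alkyl group (C3) to the monovalent copper centre; CO2 inserts into the Cu–C3 bond to give carboxylate 7 (C2–C3), whose copper salt undergoes intramolecular oxidative addition into the neighbouring C8a–Br bond and C–O reductive elimination from trivalent copper (O1–C8a), after which CuBr is returned to copper tert-butoxide by the base. The closest known reaction types are the copper-catalysed carboxylation of alkylboron compounds with CO2 and the copper-catalysed Ullmann-type O-arylation of carboxylates with aryl halides, which use the same kind of monovalent copper/N-ligand catalyst, so that CO2 acts here as the two-atom partner of the C3–C4–C4a–C8a unit in a formal [4+2] annulation. The lactone ring C (O1, C2, C3, C4, C4a, C8a) is closed by aryl C–O coupling in a 6-exo sense through a seven-membered cupracycle, which the tether should favour over intermolecular ester formation. No stereocentre is formed; C4 (set in step 3) lies next to the metal-bearing carbon and is at risk only if the alkylcopper species undergoes β-hydride elimination and re-addition. The selectivity needed is therefore CO2 insertion ahead of β-hydride elimination, protodemetalation and reduction of the C–Br bond, with C–Br activation only once the carboxylate is in place; this is secured by forming the borate first, saturating with CO2 at 60 °C, where alkylcopper species insert CO2 readily and aryl bromides are still inert to copper, and heating to 110 °C only afterwards. Both helpers, the boronate on C3 and the bromine on C8a, leave in this step, and the electron-rich aryl bromide is the slow partner, which is why the bidentate phenanthroline ligand and the high effective molarity of the tethered carboxylate are relied on.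

Step 5
Reactants: 8 (4R)-5,7-dimethoxy-4-(4-methoxyphenyl)-3,4-dihydro-2H-chromen-2-one
Product: 10 (3S,4R)-5,7-dimethoxy-4-(4-methoxyphenyl)-3-(prop-2-en-1-yl)-3,4-dihydro-2H-chromen-2-one, via lithium enolate 9 (not isolated)
Conditions: LiN(SiMe3)2 (1.05 equiv), THF, −78 °C; allyl bromide (1.5 equiv), −78 to −40 °C
Reagents that add atoms: allyl bromide (3-bromoprop-1-ene), C=CCBr
Why: Kinetic lithium enolate alkylation, in which the C4 aryl group, held pseudo-axial by the peri 5-methoxy group, blocks one face of enolate 9 so that allyl bromide adds to C3 from the opposite face and sets the 3,4-trans relationship (3S in 10, the same spatial arrangement that is called 3R once C3' is in place) by substrate control.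

Step 6
Reactants: 10 (3S,4R)-5,7-dimethoxy-4-(4-methoxyphenyl)-3-(prop-2-en-1-yl)-3,4-dihydro-2H-chromen-2-one
Product: 12 2-[(3S,4R)-5,7-dimethoxy-4-(4-methoxyphenyl)-2-oxo-3,4-dihydro-2H-chromen-3-yl]acetaldehyde, via diol 11 (not isolated)
Conditions: OsO4 (2 mol %), NaIO4 (4 equiv), 2,6-lutidine (2 equiv), 1,4-dioxane–H2O (3:1), rt
Reagents that add atoms: osmium tetroxide, O=[Os](=O)(=O)=O; sodium periodate, [Na+].[O-]I(=O)(=O)=O
Why: Lemieux–Johnson oxidative cleavage (osmium-catalysed dihydroxylation to diol 11 and periodate glycol cleavage) should turn the terminal alkene into the aldehyde without touching the electron-rich aromatic rings that ozone could attack, and the lutidine buffer keeps C3 from epimerising.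

Step 7
Reactants: 13 1,2,3,4-tetramethoxybenzene
Product: 16 2,3,4,5-tetramethoxyphenol, via aryllithium 14 (not isolated), via dimethyl arylboronate 15 (not isolated)
Conditions: n-butyllithium (1.1 equiv), TMEDA, THF, 0 °C; B(OMe)3 (1.5 equiv), −78 °C to rt; H2O2 (30 % aq), 0 °C to rt
Reagents that add atoms: hydrogen peroxide, OO
Why: Directed ortho-lithiation of the aryl methyl ether (the two free ring positions of 13 are equivalent), borylation and oxidative 1,2-migration of the aryl group from boron to oxygen should give the pentaoxygenated phenol in one pot.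

Step 8
Reactants: 16 2,3,4,5-tetramethoxyphenol; 17 4-methoxybenzaldehyde; 18 4-methylbenzenesulfinic acid
Product: 19 2,3,4,5-tetramethoxy-6-[(4-methoxyphenyl)(4-methylbenzenesulfonyl)methyl]phenol (racemic)
Conditions: TsOH·H2O (10 mol %), CH2Cl2, rt
Reagents that add atoms: none
Why: Acid-catalysed three-component condensation (Mannich-type α-sulfonylalkylation), in which aldehyde and sulfinic acid generate a stabilised benzylic cation equivalent that attacks the only free ring position of phenol 16, ortho to the hydroxyl group, should give a stable sulfone that later releases the o-quinone methide.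

Step 9
Reactants: 12 2-[(3S,4R)-5,7-dimethoxy-4-(4-methoxyphenyl)-2-oxo-3,4-dihydro-2H-chromen-3-yl]acetaldehyde; 19 2,3,4,5-tetramethoxy-6-[(4-methoxyphenyl)(4-methylbenzenesulfonyl)methyl]phenol
Product: 21 (3R,3'S,4R,4'R)-5,5',6',7,7',8'-hexamethoxy-4,4'-bis(4-methoxyphenyl)-[3,3'-bichromane]-2,2'-dione, via o-quinone methide 20 (not isolated)
Conditions: chiral aminoindanol-derived N-mesityl triazolium tetrafluoroborate (15 mol %), 3,3',5,5'-tetra-tert-butyldiphenoquinone (1.2 equiv), Cs2CO3 (2.2 equiv), 4 Å molecular sieves, THF, 0 °C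
Reagents that add atoms: none
Why: Oxidative N-heterocyclic carbene catalysis turns aldehyde 12 into an acyl azolium and then its Z enolate, which should add to the E-configured o-quinone methide 20 (set free from 19 by base) in an endo hetero-Diels–Alder sense and lactonise with release of the carbene, the chiral triazolium fixing the face of the enolate carbon (3'S) and the endo approach placing the C4' aryl group cis to the C3' substituent (4'R), with catalyst control expected to override the influence of C3.

Step 10
Reactants: 21 (3R,3'S,4R,4'R)-5,5',6',7,7',8'-hexamethoxy-4,4'-bis(4-methoxyphenyl)-[3,3'-bichromane]-2,2'-dione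
Product: 23 (3R,3'S,4R,4'R)-5,5',6',7,7',8'-hexahydroxy-4,4'-bis(4-hydroxyphenyl)-[3,3'-bichromane]-2,2'-dione, via octakis(dibromoboryl) ether 22 (not isolated)
Conditions: BBr3 (24 equiv), CH2Cl2, −78 °C to rt; then degassed H2O, 0 °C, under argon
Reagents that add atoms: none
Why: Exhaustive Lewis-acid ether cleavage with BBr3 (methyl transfer to bromide from the aryloxy–boron adducts, then hydrolysis of 22) should free all eight phenols while the two aryl lactones, which would re-close on acidic work-up even if opened, and the four stereocentres, which meet no base, stay intact provided air is kept from the electron-rich polyphenol.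

**Compound list**
1 | 1-bromo-3,5-dimethoxybenzene | COc1cc(Br)cc(OC)c1 | starting material
2 | 4-methoxybenzoyl chloride | COc1ccc(cc1)C(Cl)=O | starting material
3 | (2-bromo-4,6-dimethoxyphenyl)(4-methoxyphenyl)methanone | COc1ccc(cc1)C(=O)c1c(Br)cc(OC)cc1OC | intermediate
4 | 1-(2-bromo-4,6-dimethoxyphenyl)-1-(4-methoxyphenyl)ethan-1-ol (racemic, first formed as its bromomagnesium alkoxide) | CC(O)(c1ccc(OC)cc1)c1c(Br)cc(OC)cc1OC | intermediate (not isolated)
5 | 1-bromo-3,5-dimethoxy-2-[1-(4-methoxyphenyl)ethenyl]benzene | C=C(c1ccc(OC)cc1)c1c(Br)cc(OC)cc1OC | intermediate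
6 | 2-[(2R)-2-(2-bromo-4,6-dimethoxyphenyl)-2-(4-methoxyphenyl)ethyl]-4,4,5,5-tetramethyl-1,3,2-dioxaborolane | COc1cc(OC)cc(Br)c1[C@@H](c1ccc(OC)cc1)CB1OC(C)(C)C(C)(C)O1 | intermediate
7 | potassium (3R)-3-(2-bromo-4,6-dimethoxyphenyl)-3-(4-methoxyphenyl)propanoate (in exchange with its copper salt) | COc1cc(OC)cc(Br)c1[C@@H](c1ccc(OC)cc1)CC(=O)[O-].[K+] | intermediate (not isolated)
8 | (4R)-5,7-dimethoxy-4-(4-methoxyphenyl)-3,4-dihydro-2H-chromen-2-one | O=C1Oc2cc(OC)cc(OC)c2[C@@H](c2ccc(OC)cc2)C1 | intermediate
9 | lithium (4R)-5,7-dimethoxy-4-(4-methoxyphenyl)-4H-chromen-2-olate | [Li+].[O-]C1=C[C@H](c2ccc(OC)cc2)c2c(OC)cc(OC)cc2O1 | intermediate (not isolated)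
10 | (3S,4R)-5,7-dimethoxy-4-(4-methoxyphenyl)-3-(prop-2-en-1-yl)-3,4-dihydro-2H-chromen-2-one (3,4-trans) | O=C1Oc2cc(OC)cc(OC)c2[C@@H](c2ccc(OC)cc2)[C@@H]1CC=C | intermediate
11 | (3S,4R)-3-(2,3-dihydroxypropyl)-5,7-dimethoxy-4-(4-methoxyphenyl)-3,4-dihydro-2H-chromen-2-one (both epimers at the new carbinol carbon) | O=C1Oc2cc(OC)cc(OC)c2[C@@H](c2ccc(OC)cc2)[C@@H]1CC(O)CO | intermediate (not isolated)
12 | 2-[(3S,4R)-5,7-dimethoxy-4-(4-methoxyphenyl)-2-oxo-3,4-dihydro-2H-chromen-3-yl]acetaldehyde | O=C1Oc2cc(OC)cc(OC)c2[C@@H](c2ccc(OC)cc2)[C@@H]1CC=O | intermediate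
13 | 1,2,3,4-tetramethoxybenzene | COc1ccc(OC)c(OC)c1OC | starting material
14 | (2,3,4,5-tetramethoxyphenyl)lithium | [Li]c1cc(OC)c(OC)c(OC)c1OC | intermediate (not isolated)
15 | dimethyl (2,3,4,5-tetramethoxyphenyl)boronate | COB(OC)c1cc(OC)c(OC)c(OC)c1OC | intermediate (not isolated)
16 | 2,3,4,5-tetramethoxyphenol | Oc1cc(OC)c(OC)c(OC)c1OC | intermediate
17 | 4-methoxybenzaldehyde | COc1ccc(C=O)cc1 | starting material
18 | 4-methylbenzenesulfinic acid | Cc1ccc(cc1)S(O)=O | starting material
19 | 2,3,4,5-tetramethoxy-6-[(4-methoxyphenyl)(4-methylbenzenesulfonyl)methyl]phenol (racemic) | COc1ccc(cc1)C(c1c(O)c(OC)c(OC)c(OC)c1OC)S(=O)(=O)c1ccc(C)cc1 | intermediate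
20 | (6E)-2,3,4,5-tetramethoxy-6-[(4-methoxyphenyl)methylidene]cyclohexa-2,4-dien-1-one | O=C1C(OC)=C(OC)C(OC)=C(OC)/C1=C\c1ccc(OC)cc1 | intermediate (not isolated)
21 | (3R,3'S,4R,4'R)-5,5',6',7,7',8'-hexamethoxy-4,4'-bis(4-methoxyphenyl)-[3,3'-bichromane]-2,2'-dione (ring C trans, ring C' cis) | O=C1Oc2cc(OC)cc(OC)c2[C@@H](c2ccc(OC)cc2)[C@@H]1[C@H]1C(=O)Oc2c(OC)c(OC)c(OC)c(OC)c2[C@H]1c1ccc(OC)cc1 | intermediate
22 | octakis(dibromoboryl) ether of 23 (all eight phenolic oxygens carry BBr2; same four stereocentres as 21) | O=C1Oc2cc(OB(Br)Br)cc(OB(Br)Br)c2[C@@H](c2ccc(OB(Br)Br)cc2)[C@@H]1[C@H]1C(=O)Oc2c(OB(Br)Br)c(OB(Br)Br)c(OB(Br)Br)c(OB(Br)Br)c2[C@H]1c1ccc(OB(Br)Br)cc1 | intermediate (not isolated)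
23 | (3R,3'S,4R,4'R)-5,5',6',7,7',8'-hexahydroxy-4,4'-bis(4-hydroxyphenyl)-[3,3'-bichromane]-2,2'-dione | O=C1Oc2cc(O)cc(O)c2[C@@H](c2ccc(O)cc2)[C@@H]1[C@H]1C(=O)Oc2c(O)c(O)c(O)c(O)c2[C@H]1c1ccc(O)cc1 | target

**Count**
Total steps: 10. Longest linear sequence: 8 steps (steps 1, 2, 3, 4, 5, 6, 9, 10); steps 7 and 8 build the second fragment.

**Steps most likely to fail**

Step 4 (proposed new method). Transfer of the alkyl group from the pinacol boronate to copper may be slow and lead to protodeboronation. β-Hydride elimination of the alkylcopper species may erode C4. The copper carboxylate may fail to engage the electron-rich, ortho-substituted aryl bromide and leave the open acid. The fallback uses known reactions only and sets out from boronate 6. Matteson homologation with (dichloromethyl)lithium, made in the flask from CH2Cl2 and LiN(i-Pr)2 (THF, −78 °C, then ZnCl2), would give 2-[(3R)-3-(2-bromo-4,6-dimethoxyphenyl)-1-chloro-3-(4-methoxyphenyl)propyl]-4,4,5,5-tetramethyl-1,3,2-dioxaborolane F1, so that C2 comes from dichloromethane and not from CO2. Buffered NaClO2 oxidation would convert it into (3R)-3-(2-bromo-4,6-dimethoxyphenyl)-3-(4-methoxyphenyl)propanoic acid F2. A separate copper-catalysed intramolecular O-arylation (CuI, 1,10-phenanthroline, Cs2CO3, DMF, 110 °C) would then form the O1–C8a bond and come back to the route at lactone 8.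

Step 9. The peri methoxy group at C5' may disturb the geometry of the quinone methide and lower the endo preference (cis against trans). The catalyst may be mismatched with the C3 stereocentre. Base may epimerise the kinetically formed cis lactone at C3'. The diphenoquinone may oxidise the electron-rich phenolate. The fallback sets out from aldehyde 12 and phenol 16. Pinnick oxidation of 12 (NaClO2, NaH2PO4, 2-methyl-2-butene) would give 2-[(3S,4R)-5,7-dimethoxy-4-(4-methoxyphenyl)-2-oxo-3,4-dihydro-2H-chromen-3-yl]acetic acid F3. Phenol 16 would be C-acylated at its only free position with acid chloride 2 (TiCl4, CH2Cl2) to give (2-hydroxy-3,4,5,6-tetramethoxyphenyl)(4-methoxyphenyl)methanone F4. Steglich esterification of the two (EDC·HCl, DMAP) would give 2,3,4,5-tetramethoxy-6-(4-methoxybenzoyl)phenyl 2-[(3S,4R)-5,7-dimethoxy-4-(4-methoxyphenyl)-2-oxo-3,4-dihydro-2H-chromen-3-yl]acetate F5. Intramolecular Knoevenagel-type condensation (TiCl4, Et3N) would close the coumarin (3R,4R)-5,5',6',7,7',8'-hexamethoxy-4,4'-bis(4-methoxyphenyl)-3,4-dihydro-2H,2'H-[3,3'-bichromene]-2,2'-dione F6. Heterogeneous hydrogenation (H2, Rh/Al2O3 or palladium on carbon) would add both hydrogens to one face of the C3'=C4' bond. Syn addition fixes the cis relation, so only the face remains to be chosen by the C3 stereocentre, and the sequence comes back to the route at 21.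

Step 3. The catalyst may not tell the two aryl groups apart well enough, or the low-valent cobalt hydride may attack the C–Br bond. The fallback sets out from alkene 5 and moves the enantio-determining event behind the lactone formation. Achiral hydroboration (pinacolborane, [Ir(cod)Cl]2, dppe) would give racemic 2-[2-(2-bromo-4,6-dimethoxyphenyl)-2-(4-methoxyphenyl)ethyl]-4,4,5,5-tetramethyl-1,3,2-dioxaborolane F7. The conditions of step 4 would take it through racemic potassium 3-(2-bromo-4,6-dimethoxyphenyl)-3-(4-methoxyphenyl)propanoate F8 to racemic 5,7-dimethoxy-4-(4-methoxyphenyl)-3,4-dihydro-2H-chromen-2-one F9. Dehydrogenation with DDQ (1,4-dioxane, reflux) would give 5,7-dimethoxy-4-(4-methoxyphenyl)-2H-chromen-2-one F10. Copper hydride asymmetric conjugate reduction (Cu(OAc)2·H2O, the enantiomer of DTBM-SEGPHOS that leads to 4R, (EtO)2MeSiH, t-BuOH, toluene), a reaction type with close precedent on 4-arylcoumarins, would then return to the route at lactone 8.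

**Further compounds**
F1 | step 4 | 2-[(3R)-3-(2-bromo-4,6-dimethoxyphenyl)-1-chloro-3-(4-methoxyphenyl)propyl]-4,4,5,5-tetramethyl-1,3,2-dioxaborolane (both epimers at C1) | COc1cc(OC)cc(Br)c1[C@@H](c1ccc(OC)cc1)CC(Cl)B1OC(C)(C)C(C)(C)O1
F2 | step 4 | (3R)-3-(2-bromo-4,6-dimethoxyphenyl)-3-(4-methoxyphenyl)propanoic acid | COc1cc(OC)cc(Br)c1[C@@H](c1ccc(OC)cc1)CC(O)=O
F3 | step 9 | 2-[(3S,4R)-5,7-dimethoxy-4-(4-methoxyphenyl)-2-oxo-3,4-dihydro-2H-chromen-3-yl]acetic acid | O=C1Oc2cc(OC)cc(OC)c2[C@@H](c2ccc(OC)cc2)[C@@H]1CC(O)=O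
F4 | step 9 | (2-hydroxy-3,4,5,6-tetramethoxyphenyl)(4-methoxyphenyl)methanone | COc1ccc(cc1)C(=O)c1c(O)c(OC)c(OC)c(OC)c1OC
F5 | step 9 | 2,3,4,5-tetramethoxy-6-(4-methoxybenzoyl)phenyl 2-[(3S,4R)-5,7-dimethoxy-4-(4-methoxyphenyl)-2-oxo-3,4-dihydro-2H-chromen-3-yl]acetate | O=C1Oc2cc(OC)cc(OC)c2[C@@H](c2ccc(OC)cc2)[C@@H]1CC(=O)Oc1c(OC)c(OC)c(OC)c(OC)c1C(=O)c1ccc(OC)cc1
F6 | step 9 | (3R,4R)-5,5',6',7,7',8'-hexamethoxy-4,4'-bis(4-methoxyphenyl)-3,4-dihydro-2H,2'H-[3,3'-bichromene]-2,2'-dione | O=C1Oc2cc(OC)cc(OC)c2[C@@H](c2ccc(OC)cc2)[C@@H]1C1=C(c2ccc(OC)cc2)c2c(OC)c(OC)c(OC)c(OC)c2OC1=O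
F7 | step 3 | racemic 2-[2-(2-bromo-4,6-dimethoxyphenyl)-2-(4-methoxyphenyl)ethyl]-4,4,5,5-tetramethyl-1,3,2-dioxaborolane | COc1cc(OC)cc(Br)c1C(c1ccc(OC)cc1)CB1OC(C)(C)C(C)(C)O1
F8 | step 3 | racemic potassium 3-(2-bromo-4,6-dimethoxyphenyl)-3-(4-methoxyphenyl)propanoate | COc1cc(OC)cc(Br)c1C(c1ccc(OC)cc1)CC(=O)[O-].[K+]
F9 | step 3 | racemic 5,7-dimethoxy-4-(4-methoxyphenyl)-3,4-dihydro-2H-chromen-2-one | O=C1Oc2cc(OC)cc(OC)c2C(c2ccc(OC)cc2)C1
F10 | step 3 | 5,7-dimethoxy-4-(4-methoxyphenyl)-2H-chromen-2-one | O=C1C=C(c2ccc(OC)cc2)c2c(OC)cc(OC)cc2O1
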